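Slowness is the thing to measure here: find how long G lasts against J, then count how many such spans the flask is given.

all flasks: G 0.25 M (fed, over 12 s)

| run | J | remark | time |
|---|---|---|---|
| spring | 1 equiv | run made earlier; the fed solution adds 0.25 times the starting volume |  |
| midnight | 2.3 equiv | run made earlier; the fed solution adds 0.25 times the starting volume |  |
| autumn | 5.4 equiv | run made earlier; the fed solution adds 0.25 times the starting volume |  |
| Wednesday's | 1.20 equiv | the fed solution adds 0.25 times the starting volume | 4.0 min |
| Saturday's | 2.40 equiv | the fed solution adds 0.25 times the starting volume | 4.0 min |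
| Friday's | 4.80 equiv | the fed solution adds 0.25 times the starting volume | 4.0 min |

| run | time / min | G / % | Z / % |
|---|---|---|---|
| spring | 0.500 | 82 | 14 |
| spring | 1.00 | 68 | 15 |
| spring | 1.50 | 59 | 19 |
| spring | 2.50 | 46 | 26 |
| spring | 3.00 | 43 | 27 |
| midnight | 0.250 | 87 | 11 |
| midnight | 0.667 | 61 | 23 |
| midnight | 1.33 | 43 | 39 |
| midnight | 2.00 | 24 | 39 |
| midnight | 3.00 | 16 | 46 |
| autumn | 0.250 | 72 | 27 |
| autumn | 0.417 | 51 | 39 |
| autumn | 0.833 | 21 | 52 |
| autumn | 1.33 | 8 | 58 |
| autumn | 3.00 | 3 | 62 |

(each reading ± 2 percentage points)

- charges are per starting volume, the dose included; the dosed solution carries all of it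
- the numbers in the tables scatter by 2 percentage points (one standard deviation)

- part of the G that has reacted at the end, Wednesday's
- part of the G that has reacted at the end, Saturday's
- part of the G that has reacted at the end, Friday's
- what raising the equivalents of J from its lowest to its highest value here does to the part of the G that has reacted (changes below 5 percentage points count as none) (it falls / it rises / no change)

How slow is G? In the autumn run, with J charged at 5.4 equiv (treat it as pseudo-first-order, J held at its charge), the readings of G fall from 51% to 8% between 0.417 min and 1.33 min. That reads as a rate of 2.03 min⁻¹. Take this rate as proportional to J. Then τ = 2.66 min, the time constant of G against one equivalent of J, and with n equivalents it is τ/n.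

Does the feed matter? It lasts 0.2 min, shorter than the 0.554 min that τ/n gives for Friday's, so start the clock at mid-feed, which gives T = 3.90 min up to the reading at 4.0 min.

Does J hold still? Assume not: let one J go with each G. Then G left = (n−1)/(n·exp((n−1)T/τ)−1). Test this on the midnight run at 3.00 min: it gives 15.3% against a reading of 16%.

My reckoning for the reacted part is 67.1% for Wednesday's, 92.1% for Saturday's and 99.7% for Friday's. It rises by 33 percentage points, past the 5 points that count as a change.

The forecast gives 70%, 92% and 99%, with the trend "it rises", holding that “G disappearance fits first order in J”.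

The flasks give 68.2% for Wednesday's, 89.2% for Saturday's and 99.6% for Friday's; across the range, it rises by 31 points.

    G + J → E + Z (k = 0.0360 M⁻¹ s⁻¹)
    J + E ⇌ D, settled at all times (K = 2500 M⁻¹)
    Z ⇌ Q (K = 0.540, k = 0.0370 s⁻¹)
    2 G → X (k = 0.00690 M⁻¹ s⁻¹)

In Friday's flask Z has a half-life of 0.31 min by the forward rate from Z to Q, counted without the way back, shorter than the 0.459 min by which half the turnover of G with J up to the asked time is done. At 4.00 min that flask holds Z at 62.2% and Q at 33.5%, with G down to 0.433%.

Now take one more flask, like Friday's but with 2.90 equiv of J: τ/n is 0.917 min, and the formula puts the reacted part at 95.9%. The flask gives 93.9%.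

All runs were generated by integration for an exercise; scatter was added.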